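The trimer is cut at both interflavan C4–C8 bonds into a catechin C4 cation and two gallocatechin units, both drawn from one benzylated gallocatechin acetate. In that unit ring C is not closed by etherification. Its ether oxygen O1 and its methylene C4 sit on the neighbouring ring A carbons C8a and C4a; in the precursor both hang on C8a, in a spiro oxolane on a cyclohexadienone that already holds C2 and C3 in their final configuration. Carbonyl reduction and ionisation of the dienol then shift C4 to C4a: the oxolane becomes the pyran, ring A becomes aromatic, and the auxiliary oxygen at C6 is lost.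

Key step: step 10

Remark: the target is read with all three units 2R,3S (2,3-trans) and both interflavan bonds 3,4-trans; 1, 7 and 19 are taken as commercial.

Step 1
Reactants: 1 1,3-bis(benzyloxy)benzene
Product: 4 2,6-bis(benzyloxy)phenol, via aryllithium 2 (not isolated), via lithium aryltrimethoxyborate 3 (not isolated)
Conditions: n-BuLi, THF, 0 °C; B(OMe)3, −78 °C to rt; H2O2 (30%), NaOH (aq), 0 °C
Reagents that add atoms: hydrogen peroxide, OO
Why: Directed ortho-metalation at the carbon flanked by both benzyloxy groups, borylation and oxidative boron-to-oxygen 1,2-shift (boronate oxidation) should give the phenol, the low temperature keeping benzylic deprotonation and Wittig rearrangement slow.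

Step 2
Reactants: 4 2,6-bis(benzyloxy)phenol
Product: 5 2,6-bis(benzyloxy)-4-bromophenol
Conditions: NBS, CH2Cl2, −20 to 0 °C
Reagents that add atoms: N-bromosuccinimide, O=C1CCC(=O)N1Br
Why: Electrophilic aromatic bromination directed para by the free hydroxyl group, both ortho positions being blocked.

Step 3
Reactants: 5 2,6-bis(benzyloxy)-4-bromophenol
Product: 6 [2,6-bis(benzyloxy)-4-bromophenoxy](tert-butyl)dimethylsilane
Conditions: TBSCl, imidazole, DMF, rt
Reagents that add atoms: tert-butyldimethylsilyl chloride, CC(C)(C)[Si](C)(C)Cl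
Why: Silylation of the phenol, so that the aryl bromide can be turned into a Grignard reagent.

Step 4
Reactants: 7 3,4,5-tris(benzyloxy)benzaldehyde
Product: 8 rac-1-[3,4,5-tris(benzyloxy)phenyl]prop-2-en-1-ol
Conditions: CH2=CHMgBr, THF, −78 to 0 °C; NH4Cl (aq)
Reagents that add atoms: vinylmagnesium bromide, C=C[Mg]Br
Why: Grignard 1,2-addition to the aldehyde gives the racemic secondary allylic alcohol needed for the resolution.

Step 5
Reactants: 8 rac-1-[3,4,5-tris(benzyloxy)phenyl]prop-2-en-1-ol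
Product: 9 (R)-[(2S)-oxiran-2-yl][3,4,5-tris(benzyloxy)phenyl]methanol (erythro epoxy alcohol)
Conditions: Ti(OiPr)4 (0.15 equiv), D-(−)-diisopropyl tartrate (0.2 equiv), t-BuOOH (0.55 equiv), 4 Å molecular sieves, CH2Cl2, −20 °C
Reagents that add atoms: tert-butyl hydroperoxide, CC(C)(C)OO
Why: Sharpless kinetic resolution by asymmetric epoxidation: with D-(−)-diisopropyl tartrate the (S)-alcohol should be epoxidised much faster than the (R)-alcohol, oxygen being delivered to the alkene face dictated by the tartrate from the rotamer that turns the carbinol hydrogen toward titanium, which sets the oxirane carbon as S and the erythro relation of the two oxygens; the reaction is stopped near half conversion (at most half of 8 can be used) and unreacted (R)-8 is separated.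

Step 6
Reactants: 6 [2,6-bis(benzyloxy)-4-bromophenoxy](tert-butyl)dimethylsilane; 9 (R)-[(2S)-oxiran-2-yl][3,4,5-tris(benzyloxy)phenyl]methanol
Product: 11 (1R,2S)-3-{3,5-bis(benzyloxy)-4-[(tert-butyldimethylsilyl)oxy]phenyl}-1-[3,4,5-tris(benzyloxy)phenyl]propane-1,2-diol, via arylmagnesium bromide 10 (not isolated)
Conditions: 6, Mg, THF, 50 °C; 9 pre-treated with MeMgBr (1 equiv), THF, −40 °C; then CuI (10 mol %), −30 to 0 °C; NH4Cl (aq)
Reagents that add atoms: none
Why: Copper-catalysed SN2 opening of the terminal epoxide by the aryl Grignard reagent at the unhindered CH2 carbon forms the aryl–CH2 bond without touching either stereocentre, so the erythro (1R,2S) diol should result.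

Step 7
Reactants: 11 (1R,2S)-3-{3,5-bis(benzyloxy)-4-[(tert-butyldimethylsilyl)oxy]phenyl}-1-[3,4,5-tris(benzyloxy)phenyl]propane-1,2-diol
Product: 12 (1R,2S)-3-[3,5-bis(benzyloxy)-4-hydroxyphenyl]-1-[3,4,5-tris(benzyloxy)phenyl]propane-1,2-diol
Conditions: n-Bu4NF, AcOH, THF, 0 °C, under argon
Reagents that add atoms: none
Why: Fluoride-induced desilylation of the aryl silyl ether, buffered so that the electron-rich phenolate is not exposed to air oxidation.

Step 8
Reactants: 12 (1R,2S)-3-[3,5-bis(benzyloxy)-4-hydroxyphenyl]-1-[3,4,5-tris(benzyloxy)phenyl]propane-1,2-diol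
Product: 13 (2R,3S)-7,9-bis(benzyloxy)-3-hydroxy-2-[3,4,5-tris(benzyloxy)phenyl]-1-oxaspiro[4.5]deca-6,9-dien-8-one
Conditions: PhI(OAc)2, CF3CH2OH/CH2Cl2, −20 °C; NaHCO3 (aq)
Reagents that add atoms: none
Why: Oxidative dearomatisation of the phenol with the trivalent iodine reagent (spiroetherification): ligand exchange at iodine and loss of iodobenzene make the para carbon electrophilic, and the benzylic hydroxyl closes the oxolane by 5-exo attack (the other hydroxyl could only form an oxetane) with no C–O bond at either stereocentre broken, the spiro carbon being non-stereogenic because the dienone ring is symmetric.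

Step 9
Reactants: 13 (2R,3S)-7,9-bis(benzyloxy)-3-hydroxy-2-[3,4,5-tris(benzyloxy)phenyl]-1-oxaspiro[4.5]deca-6,9-dien-8-one
Product: 14 (2R,3S)-7,9-bis(benzyloxy)-8-oxo-2-[3,4,5-tris(benzyloxy)phenyl]-1-oxaspiro[4.5]deca-6,9-dien-3-yl acetate
Conditions: Ac2O, pyridine, DMAP (cat.), CH2Cl2, rt
Reagents that add atoms: acetic anhydride, CC(=O)OC(C)=O
Why: DMAP-catalysed acylation of the only hydroxyl group, so that triflic anhydride in step 10 meets a single alcohol and the 3-acetate can later act as participating group.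

Step 10
Reactants: 14 (2R,3S)-7,9-bis(benzyloxy)-8-oxo-2-[3,4,5-tris(benzyloxy)phenyl]-1-oxaspiro[4.5]deca-6,9-dien-3-yl acetate
Product: 17 (2R,3S)-5,7-bis(benzyloxy)-2-[3,4,5-tris(benzyloxy)phenyl]-3,4-dihydro-2H-chromen-3-yl acetate (3-O-acetyl-penta-O-benzyl-(+)-gallocatechin), via spiro dienol 15 (not isolated), via dienyl triflate 16 (not isolated)
Conditions: NaBH4, CeCl3·7H2O, MeOH/THF, −78 °C; NaHCO3 work-up; then Tf2O, 2,6-di-tert-butyl-4-methylpyridine, CH2Cl2, −78 to −20 °C
Reagents that add atoms: none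
Why: Proposed new method: Luche 1,2-reduction should give the dienol 15, and its O-triflation in the presence of a hindered pyridine base (so that the spiro ether oxygen is never protonated) should give the doubly allylic triflate 16, which ionises to a 6,6-disubstituted cyclohexadienyl cation carrying its charge on the two CH carbons next to the spiro carbon. A 1,2-shift of the oxolane CH2 (future C4) from the spiro carbon (future C8a) to one of these two equivalent carbons (future C4a) gives an arenium ion stabilised by O1 and both benzyloxy groups, and loss of the proton from C4a makes ring A aromatic, the added hydride ending as H-6. The closest known reaction type is the dienol–benzene rearrangement of 4,4-disubstituted cyclohexadienols, together with the dienone–phenol rearrangement of quinol ethers in which carbon likewise migrates away from the oxygen-bearing carbon; it has not been shown for a spiro-ether dienol forced to ionise at the carbinol carbon. Ring C is closed by ring expansion of the oxolane through this 1,2-alkyl shift (the C4–C8a bond breaks as the C4–C4a bond forms), not by a cyclisation. No stereocentre is created or touched, since C2 and C3 keep all four of their bonds, so the 2R,3S configuration of 14 is carried over unchanged. The step needs migration of carbon in preference to migration of O1 and to loss of the spiro ether oxygen: the cation has no β-hydrogen and can become aromatic only through a shift, the base-buffered medium leaves the spiro C–O bond unactivated, and only the carbon shift leaves an oxygen lone pair on the electron-poor carbon.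

Step 11
Reactants: 17 3-O-acetyl-penta-O-benzyl-(+)-gallocatechin
Product: 18 (2R,3S,4S)-5,7-bis(benzyloxy)-4-(2-ethoxyethoxy)-2-[3,4,5-tris(benzyloxy)phenyl]-3,4-dihydro-2H-chromen-3-yl acetate
Conditions: DDQ, 2-ethoxyethanol, CH2Cl2, rt
Reagents that add atoms: 2-ethoxyethanol, CCOCCO
Why: Oxidative C4 functionalisation with DDQ: hydride abstraction from the benzylic C4–H activated by the electron-rich ring A gives the C4 cation, which the alcohol traps (the 4S ether is expected, and its configuration is erased when C4 is ionised again in the coupling).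

Step 12
Reactants: 19 (+)-catechin
Product: 20 (2R,3S)-5,7-bis(benzyloxy)-2-[3,4-bis(benzyloxy)phenyl]-3,4-dihydro-2H-chromen-3-ol (5,7,3',4'-tetra-O-benzyl-(+)-catechin)
Conditions: BnBr, K2CO3, DMF, 0 °C to rt
Reagents that add atoms: benzyl bromide, BrCc1ccccc1
Why: Williamson etherification of the four phenolic hydroxyl groups, which are far more acidic than the secondary alcohol.

Step 13
Reactants: 20 5,7,3',4'-tetra-O-benzyl-(+)-catechin
Product: 21 (2R,3S,4S)-5,7-bis(benzyloxy)-2-[3,4-bis(benzyloxy)phenyl]-4-(2-ethoxyethoxy)-3,4-dihydro-2H-chromen-3-ol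
Conditions: DDQ, 2-ethoxyethanol, CH2Cl2, rt
Reagents that add atoms: 2-ethoxyethanol, CCOCCO
Why: Oxidative C4 functionalisation with DDQ as in step 11, hydride abstraction at C4 followed by capture of the cation by the alcohol.

Step 14
Reactants: 21 (2R,3S,4S)-5,7-bis(benzyloxy)-2-[3,4-bis(benzyloxy)phenyl]-4-(2-ethoxyethoxy)-3,4-dihydro-2H-chromen-3-ol
Product: 22 (2R,3S,4S)-5,7-bis(benzyloxy)-2-[3,4-bis(benzyloxy)phenyl]-4-(2-ethoxyethoxy)-3,4-dihydro-2H-chromen-3-yl acetate
Conditions: Ac2O, pyridine, DMAP (cat.), CH2Cl2, rt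
Reagents that add atoms: acetic anhydride, CC(=O)OC(C)=O
Why: Acylation installs the 3-acetate that will act as participating group in the coupling.

Step 15
Reactants: 18 (2R,3S,4S)-5,7-bis(benzyloxy)-4-(2-ethoxyethoxy)-2-[3,4,5-tris(benzyloxy)phenyl]-3,4-dihydro-2H-chromen-3-yl acetate; 17 3-O-acetyl-penta-O-benzyl-(+)-gallocatechin
Product: 23 [3-O-acetyl-penta-O-benzylgallocatechin]-(4α→8)-[3-O-acetyl-penta-O-benzylgallocatechin]
Conditions: TMSOTf (0.5 equiv), CH2Cl2, −78 °C; 17 in excess (4 equiv, recovered); Et3N quench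
Reagents that add atoms: none
Why: Lewis acid-promoted Friedel–Crafts-type flavan coupling: TMSOTf ionises the C4 ether, the 3-acetate bridges the cation on the β face (acetoxonium ion) and C8 of 17 attacks from the α face, which sets the new C4 centre 3,4-trans (4α), the excess of 17 suppressing self-condensation of 18.

Step 16
Reactants: 22 (2R,3S,4S)-5,7-bis(benzyloxy)-2-[3,4-bis(benzyloxy)phenyl]-4-(2-ethoxyethoxy)-3,4-dihydro-2H-chromen-3-yl acetate; 23 [3-O-acetyl-penta-O-benzylgallocatechin]-(4α→8)-[3-O-acetyl-penta-O-benzylgallocatechin]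
Product: 24 tris(3-O-acetyl)-tetradeca-O-benzyl derivative of the target
Conditions: TMSOTf (0.5 equiv), CH2Cl2, −78 °C; 23 in excess (2.5 equiv, recovered); Et3N quench
Reagents that add atoms: none
Why: The same acetoxonium-controlled Friedel–Crafts-type coupling, the catechin C4 cation being attacked from the α face (new centre 3,4-trans, 4α) by C8 of the upper unit of 23, the only free position next to the ring oxygen (the other open sites are C6 carbons flanked by two benzyloxy groups).

Step 17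
Reactants: 24 the tris-acetate of the tetradeca-O-benzyl trimer
Product: 25 tetradeca-O-benzyl derivative of the target
Conditions: n-Bu4NOH (40% aq), THF, rt
Reagents that add atoms: none
Why: Saponification of the three acetates under mild basic conditions that leave the benzyl ethers and the interflavan bonds intact.

Step 18
Reactants: 25 tetradeca-O-benzyl derivative of the target
Product: 26 target
Conditions: H2 (1 atm), Pd(OH)2/C, THF/MeOH/H2O, rt; filtration and freeze-drying under argon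
Reagents that add atoms: none
Why: Hydrogenolysis of the fourteen benzyl ethers under neutral conditions, which spares the acid-labile interflavan bonds and the stereocentres.

Compound list
1 | 1,3-bis(benzyloxy)benzene | c1ccccc1COc1cccc(OCc2ccccc2)c1 | starting material
2 | [2,6-bis(benzyloxy)phenyl]lithium | [Li]c1c(OCc2ccccc2)cccc1OCc1ccccc1 | intermediate
3 | lithium [2,6-bis(benzyloxy)phenyl]trimethoxyborate | [Li+].CO[B-](OC)(OC)c1c(OCc2ccccc2)cccc1OCc1ccccc1 | intermediate
4 | 2,6-bis(benzyloxy)phenol | Oc1c(OCc2ccccc2)cccc1OCc1ccccc1 | intermediate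
5 | 2,6-bis(benzyloxy)-4-bromophenol | Oc1c(OCc2ccccc2)cc(Br)cc1OCc1ccccc1 | intermediate
6 | [2,6-bis(benzyloxy)-4-bromophenoxy](tert-butyl)dimethylsilane | CC(C)(C)[Si](C)(C)Oc1c(OCc2ccccc2)cc(Br)cc1OCc1ccccc1 | intermediate
7 | 3,4,5-tris(benzyloxy)benzaldehyde | O=Cc1cc(OCc2ccccc2)c(OCc2ccccc2)c(OCc2ccccc2)c1 | starting material
8 | rac-1-[3,4,5-tris(benzyloxy)phenyl]prop-2-en-1-ol | OC(C=C)c1cc(OCc2ccccc2)c(OCc2ccccc2)c(OCc2ccccc2)c1 | intermediate
9 | (R)-[(2S)-oxiran-2-yl][3,4,5-tris(benzyloxy)phenyl]methanol | O[C@H](c1cc(OCc2ccccc2)c(OCc2ccccc2)c(OCc2ccccc2)c1)[C@@H]1CO1 | intermediate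
10 | {3,5-bis(benzyloxy)-4-[(tert-butyldimethylsilyl)oxy]phenyl}magnesium bromide | CC(C)(C)[Si](C)(C)Oc1c(OCc2ccccc2)cc([Mg]Br)cc1OCc1ccccc1 | intermediate
11 | (1R,2S)-3-{3,5-bis(benzyloxy)-4-[(tert-butyldimethylsilyl)oxy]phenyl}-1-[3,4,5-tris(benzyloxy)phenyl]propane-1,2-diol | CC(C)(C)[Si](C)(C)Oc1c(OCc2ccccc2)cc(C[C@H](O)[C@H](O)c2cc(OCc3ccccc3)c(OCc3ccccc3)c(OCc3ccccc3)c2)cc1OCc1ccccc1 | intermediate
12 | (1R,2S)-3-[3,5-bis(benzyloxy)-4-hydroxyphenyl]-1-[3,4,5-tris(benzyloxy)phenyl]propane-1,2-diol | Oc1c(OCc2ccccc2)cc(C[C@H](O)[C@H](O)c2cc(OCc3ccccc3)c(OCc3ccccc3)c(OCc3ccccc3)c2)cc1OCc1ccccc1 | intermediate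
13 | (2R,3S)-7,9-bis(benzyloxy)-3-hydroxy-2-[3,4,5-tris(benzyloxy)phenyl]-1-oxaspiro[4.5]deca-6,9-dien-8-one | O=C1C(OCc3ccccc3)=CC2(C=C1OCc1ccccc1)O[C@H](c1cc(OCc3ccccc3)c(OCc3ccccc3)c(OCc3ccccc3)c1)[C@@H](O)C2 | intermediate
14 | (2R,3S)-7,9-bis(benzyloxy)-8-oxo-2-[3,4,5-tris(benzyloxy)phenyl]-1-oxaspiro[4.5]deca-6,9-dien-3-yl acetate | O=C1C(OCc3ccccc3)=CC2(C=C1OCc1ccccc1)O[C@H](c1cc(OCc3ccccc3)c(OCc3ccccc3)c(OCc3ccccc3)c1)[C@@H](OC(C)=O)C2 | intermediate
15 | (2R,3S)-7,9-bis(benzyloxy)-8-hydroxy-2-[3,4,5-tris(benzyloxy)phenyl]-1-oxaspiro[4.5]deca-6,9-dien-3-yl acetate (both C8 epimers, which converge) | OC1C(OCc3ccccc3)=CC2(C=C1OCc1ccccc1)O[C@H](c1cc(OCc3ccccc3)c(OCc3ccccc3)c(OCc3ccccc3)c1)[C@@H](OC(C)=O)C2 | intermediate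
16 | (2R,3S)-7,9-bis(benzyloxy)-8-[(trifluoromethanesulfonyl)oxy]-2-[3,4,5-tris(benzyloxy)phenyl]-1-oxaspiro[4.5]deca-6,9-dien-3-yl acetate (both C8 epimers) | FC(F)(F)S(=O)(=O)OC1C(OCc3ccccc3)=CC2(C=C1OCc1ccccc1)O[C@H](c1cc(OCc3ccccc3)c(OCc3ccccc3)c(OCc3ccccc3)c1)[C@@H](OC(C)=O)C2 | intermediate
17 | (2R,3S)-5,7-bis(benzyloxy)-2-[3,4,5-tris(benzyloxy)phenyl]-3,4-dihydro-2H-chromen-3-yl acetate (3-O-acetyl-penta-O-benzyl-(+)-gallocatechin) | c1ccccc1COc1cc(OCc3ccccc3)c2c(c1)O[C@H](c1cc(OCc3ccccc3)c(OCc3ccccc3)c(OCc3ccccc3)c1)[C@@H](OC(C)=O)C2 | intermediate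
18 | (2R,3S,4S)-5,7-bis(benzyloxy)-4-(2-ethoxyethoxy)-2-[3,4,5-tris(benzyloxy)phenyl]-3,4-dihydro-2H-chromen-3-yl acetate | c1ccccc1COc1cc(OCc3ccccc3)c2c(c1)O[C@H](c1cc(OCc3ccccc3)c(OCc3ccccc3)c(OCc3ccccc3)c1)[C@@H](OC(C)=O)[C@H]2OCCOCC | intermediate
19 | (+)-catechin, (2R,3S) | Oc1cc(O)c2c(c1)O[C@H](c1ccc(O)c(O)c1)[C@@H](O)C2 | starting material
20 | (2R,3S)-5,7-bis(benzyloxy)-2-[3,4-bis(benzyloxy)phenyl]-3,4-dihydro-2H-chromen-3-ol | c1ccccc1COc1cc(OCc3ccccc3)c2c(c1)O[C@H](c1ccc(OCc3ccccc3)c(OCc3ccccc3)c1)[C@@H](O)C2 | intermediate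
21 | (2R,3S,4S)-5,7-bis(benzyloxy)-2-[3,4-bis(benzyloxy)phenyl]-4-(2-ethoxyethoxy)-3,4-dihydro-2H-chromen-3-ol | c1ccccc1COc1cc(OCc3ccccc3)c2c(c1)O[C@H](c1ccc(OCc3ccccc3)c(OCc3ccccc3)c1)[C@@H](O)[C@H]2OCCOCC | intermediate
22 | (2R,3S,4S)-5,7-bis(benzyloxy)-2-[3,4-bis(benzyloxy)phenyl]-4-(2-ethoxyethoxy)-3,4-dihydro-2H-chromen-3-yl acetate | c1ccccc1COc1cc(OCc3ccccc3)c2c(c1)O[C@H](c1ccc(OCc3ccccc3)c(OCc3ccccc3)c1)[C@@H](OC(C)=O)[C@H]2OCCOCC | intermediate
23 | [3-O-acetyl-5,7,3',4',5'-penta-O-benzylgallocatechin]-(4α→8)-[3-O-acetyl-5,7,3',4',5'-penta-O-benzylgallocatechin] | c1ccccc1COc1cc(OCc3ccccc3)c2c(c1)O[C@H](c1cc(OCc3ccccc3)c(OCc3ccccc3)c(OCc3ccccc3)c1)[C@@H](OC(C)=O)[C@@H]2c1c(OCc3ccccc3)cc(OCc3ccccc3)c2c1O[C@H](c1cc(OCc3ccccc3)c(OCc3ccccc3)c(OCc3ccccc3)c1)[C@@H](OC(C)=O)C2 | intermediate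
24 | tris(3-O-acetyl)-tetradeca-O-benzyl derivative of the target | c1ccccc1COc1cc(OCc3ccccc3)c2c(c1)O[C@H](c1ccc(OCc3ccccc3)c(OCc3ccccc3)c1)[C@@H](OC(C)=O)[C@@H]2c1c(OCc3ccccc3)cc(OCc3ccccc3)c2c1O[C@H](c1cc(OCc3ccccc3)c(OCc3ccccc3)c(OCc3ccccc3)c1)[C@@H](OC(C)=O)[C@@H]2c1c(OCc3ccccc3)cc(OCc3ccccc3)c2c1O[C@H](c1cc(OCc3ccccc3)c(OCc3ccccc3)c(OCc3ccccc3)c1)[C@@H](OC(C)=O)C2 | intermediate
25 | tetradeca-O-benzyl derivative of the target | c1ccccc1COc1cc(OCc3ccccc3)c2c(c1)O[C@H](c1ccc(OCc3ccccc3)c(OCc3ccccc3)c1)[C@@H](O)[C@@H]2c1c(OCc3ccccc3)cc(OCc3ccccc3)c2c1O[C@H](c1cc(OCc3ccccc3)c(OCc3ccccc3)c(OCc3ccccc3)c1)[C@@H](O)[C@@H]2c1c(OCc3ccccc3)cc(OCc3ccccc3)c2c1O[C@H](c1cc(OCc3ccccc3)c(OCc3ccccc3)c(OCc3ccccc3)c1)[C@@H](O)C2 | intermediate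
26 | CNP0188605.2 | Oc1cc(O)c2c(c1)O[C@H](c1ccc(O)c(O)c1)[C@@H](O)[C@@H]2c1c(O)cc(O)c2c1O[C@H](c1cc(O)c(O)c(O)c1)[C@@H](O)[C@@H]2c1c(O)cc(O)c2c1O[C@H](c1cc(O)c(O)c(O)c1)[C@@H](O)C2 | target

Total step count: 18 steps.
Longest linear sequence: 13 steps (steps 1–3, 6–11, 15–18).

Steps most likely to fail

Step 10 (key step, proposed new method). The carbon shift may be outrun by heterolysis of the spiro C–O bond (return to an open-chain phenol), by migration of O1 instead of C4, or by collapse of the ion pair without rearrangement. The fallback runs the same ring expansion at the dienone stage, where the spiro oxygen cannot be lost, using known chemistry. It sets out from 14: BF3·OEt2 in CH2Cl2 (−40 to 0 °C) should induce a dienone–phenol rearrangement, C4 again moving from C8a to C4a, to give (2R,3S)-5,7-bis(benzyloxy)-6-hydroxy-2-[3,4,5-tris(benzyloxy)phenyl]-3,4-dihydro-2H-chromen-3-yl acetate F1. The surplus phenol would be removed by triflation (Tf2O, pyridine) to the aryl triflate F2 and palladium-catalysed reduction (Pd(OAc)2, 1,3-bis(diphenylphosphino)propane, HCO2H, Et3N, DMF, 70 °C), which comes back to the route at 17.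

Step 16. Attack of the dimer may not stay confined to C8 of its upper unit, and the electrophile or the product may condense further. The fallback reverses the order of bond formation with a thioether as latent leaving group (orthogonal activation). It sets out from 18: phenylmethanethiol and BF3·OEt2 (CH2Cl2, −78 °C) should give, through the acetoxonium ion, the 4α-benzylthio derivative of 3-O-acetyl-penta-O-benzylgallocatechin F3. Its C–S bond is inert to TMSOTf, so F3 would serve as a monomeric nucleophile toward 22 and give [3-O-acetyl-tetra-O-benzylcatechin]-(4α→8)-[3-O-acetyl-4α-benzylthio-penta-O-benzylgallocatechin] F4. AgBF4 would then ionise the C–S bond of F4 in the presence of 17, and the route is rejoined at 24.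

Step 5. Discrimination between the enantiomers may be poor (a terminal vinyl group is epoxidised slowly), and the electron-rich benzylic carbinol may ionise on titanium and erode the configuration. The fallback sets the carbinol centre by catalytic enantioselective vinylation instead of resolution. It sets out from 7: Zn(CH=CH2)2 with the enantiomer of 3-exo-morpholinoisoborneol that delivers the (S)-carbinol should give (S)-1-[3,4,5-tris(benzyloxy)phenyl]prop-2-en-1-ol F5. Epoxidation of F5 with t-BuOOH, Ti(OiPr)4 and D-(−)-diisopropyl tartrate, now a matched directed epoxidation run to full conversion, comes back to the route at 9.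

Further compounds
F1 | step 10 | (2R,3S)-5,7-bis(benzyloxy)-6-hydroxy-2-[3,4,5-tris(benzyloxy)phenyl]-3,4-dihydro-2H-chromen-3-yl acetate | c1ccccc1COc1c(O)c(OCc3ccccc3)c2c(c1)O[C@H](c1cc(OCc3ccccc3)c(OCc3ccccc3)c(OCc3ccccc3)c1)[C@@H](OC(C)=O)C2
F2 | step 10 | (2R,3S)-5,7-bis(benzyloxy)-6-[(trifluoromethanesulfonyl)oxy]-2-[3,4,5-tris(benzyloxy)phenyl]-3,4-dihydro-2H-chromen-3-yl acetate | c1ccccc1COc1c(OS(=O)(=O)C(F)(F)F)c(OCc3ccccc3)c2c(c1)O[C@H](c1cc(OCc3ccccc3)c(OCc3ccccc3)c(OCc3ccccc3)c1)[C@@H](OC(C)=O)C2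
F3 | step 16 | 3-O-acetyl-4α-benzylthio-5,7,3',4',5'-penta-O-benzylgallocatechin (3,4-trans) | c1ccccc1COc1cc(OCc3ccccc3)c2c(c1)O[C@H](c1cc(OCc3ccccc3)c(OCc3ccccc3)c(OCc3ccccc3)c1)[C@@H](OC(C)=O)[C@@H]2SCc1ccccc1
F4 | step 16 | [3-O-acetyl-tetra-O-benzylcatechin]-(4α→8)-[3-O-acetyl-4α-benzylthio-penta-O-benzylgallocatechin] | c1ccccc1COc1cc(OCc3ccccc3)c2c(c1)O[C@H](c1ccc(OCc3ccccc3)c(OCc3ccccc3)c1)[C@@H](OC(C)=O)[C@@H]2c1c(OCc3ccccc3)cc(OCc3ccccc3)c2c1O[C@H](c1cc(OCc3ccccc3)c(OCc3ccccc3)c(OCc3ccccc3)c1)[C@@H](OC(C)=O)[C@@H]2SCc1ccccc1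
F5 | step 5 | (S)-1-[3,4,5-tris(benzyloxy)phenyl]prop-2-en-1-ol | O[C@H](c1cc(OCc2ccccc2)c(OCc2ccccc2)c(OCc2ccccc2)c1)C=C
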